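**Strategy.** The whole bicycle is made in one intramolecular Diels–Alder reaction of an acyclic vinylallene that forms C5–C10 and C3–C4 (eremophilane numbering). The step exploits C10: in the target it is the sp2 fusion carbon of the cross-conjugated dienone ring B, with C9=C10 exocyclic to ring A, so it can be the central carbon of an allene. The diene C10=C1–C2=C3(OAc) adds to the C4=C5 tiglyl alkene across a C6–C9 tether, closing ring A and ring B, leaving the dienone in place and setting the all-cis C3/C4/C5 triad; the (aR) allene axis, written from an (R) propargylic carbinol, fixes the absolute configuration. The precursor is a linear dienyl allenyl ketone.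

Key step: step 10

Locants: eremophilane numbering of the target is used in the text. Ring A is C1–C5 plus C10, ring B is C5–C10, C3 carries OAc, C4 and C5 carry the methyl groups, C8 is the ketone, C11 is the side-chain carbinol carbon and C12 the carboxyl carbon.

Assumption: compounds 1, 3, 7, 10 and 12 are taken as commercial. In step 2 the ligand enantiomer is chosen to deliver the (R) carbinol. The ligand enantiomer named in step 6 is that expected to give the stated carbinol configuration; if it induces the opposite sense, its antipode is used and nothing else changes.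

Step 1
Reactants: 1 (E)-2-methylbut-2-enal (tiglic aldehyde)
Product: 2 (E)-3-methylpent-3-en-1-yne
Conditions: Me3SiCHN2, LiN(iPr)2, THF, −78 °C to rt
Reagents that add atoms: trimethylsilyldiazomethane, C[Si](C)(C)C=[N+]=[N-]
Why: Colvin rearrangement (addition of lithiated trimethylsilyldiazomethane, Peterson elimination, 1,2-shift in the alkylidene carbene) homologates the enal to the enyne and leaves untouched the E-trisubstituted alkene that later serves as the dienophile.

Step 2
Reactants: 2 (E)-3-methylpent-3-en-1-yne; 3 tert-butyl 2-oxopropanoate (tert-butyl pyruvate)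
Product: 4 tert-butyl (2R,5E)-2-hydroxy-2,5-dimethylhept-5-en-3-ynoate
Conditions: Zn(OTf)2 (20 mol%), threo-2-(dimethylamino)-1-(4-nitrophenyl)-3-(tert-butyldimethylsilyloxy)propan-1-ol (22 mol%, enantiomer giving the drawn configuration), Et3N (30 mol%), PhMe, 70 °C, sealed tube
Reagents that add atoms: none
Why: Catalytic enantioselective addition of a zinc alkynylide to an α-keto ester, in which the chiral amino-alcohol zinc complex differentiates the two faces of the ketone and sets C11, a centre that is not touched again.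

Step 3
Reactants: 4 tert-butyl (2R,5E)-2-hydroxy-2,5-dimethylhept-5-en-3-ynoate
Product: 6 tert-butyl (2S,3Z,5E)-2-hydroxy-3-iodo-2,5-dimethylhepta-3,5-dienoate, via alkenylstannane 5 (not isolated)
Conditions: [Cp*RuCl]4 (2.5 mol%), Bu3SnH, CH2Cl2, rt; then I2, 0 °C
Reagents that add atoms: iodine, II
Why: Hydroxyl-directed ruthenium-catalysed trans-hydrostannation puts tin on the alkyne carbon next to the tertiary OH with hydrogen trans to it, and iododestannylation with retention gives the Z-iodide whose iodine (the future C8 position) is cis to C5; the change of the C2 descriptor from R to S reflects only the new substituent priorities.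

Step 4
Reactants: 6 tert-butyl (2S,3Z,5E)-2-hydroxy-3-iodo-2,5-dimethylhepta-3,5-dienoate; 7 (R)-2-methylbutanoic acid
Product: 9 tert-butyl (2S,3Z,5E)-3-iodo-2,5-dimethyl-2-{[(2R)-2-methylbutanoyl]oxy}hepta-3,5-dienoate, via acid chloride 8 (not isolated)
Conditions: 7, (COCl)2, cat. DMF, CH2Cl2, 0 °C to rt, evaporate; 6, LiN(SiMe3)2 (1.0 equiv), THF, −78 °C, then crude 8, −78 to 0 °C
Reagents that add atoms: none
Why: O-acylation of the preformed lithium alkoxide of a hindered tertiary α-hydroxy ester by an acid chloride, where one equivalent of base at low temperature should avoid ketene formation and so keep the (R) centre of the acyl group.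

Step 5
Reactants: 10 tetrabutylammonium (E)-3-oxoprop-1-en-1-olate (malondialdehyde tetrabutylammonium salt)
Product: 11 (E)-3-oxoprop-1-en-1-yl acetate
Conditions: AcCl, CH2Cl2, −78 to 0 °C
Reagents that add atoms: acetyl chloride, CC(Cl)=O
Why: O-acylation of the W-shaped malondialdehyde enolate should give the E-configured β-acyloxyacrolein, which already carries the C3 acetate of the target.

Step 6
Reactants: 11 (E)-3-oxoprop-1-en-1-yl acetate; 12 3,3-diethoxyprop-1-yne
Product: 13 (1E,3R)-6,6-diethoxy-3-hydroxyhex-1-en-4-yn-1-yl acetate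
Conditions: Me2Zn, (S,S)-ProPhenol (10 mol%), Ph3P=O (20 mol%), PhMe, 4 °C, slow addition of 11
Reagents that add atoms: none
Why: Dinuclear zinc–ProPhenol catalysed enantioselective alkynylation of an enal, in which the catalyst sets the C1 carbinol as (R), the centre that later encodes the allene axis.

Step 7
Reactants: 13 (1E,3R)-6,6-diethoxy-3-hydroxyhex-1-en-4-yn-1-yl acetate
Product: 14 (1E,3R)-3-hydroxy-6-oxohex-1-en-4-yn-1-yl acetate
Conditions: Amberlyst-15, acetone/H2O (20:1), 0 °C to rt
Reagents that add atoms: water, O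
Why: Mild acid-catalysed acetal hydrolysis should unmask the ynal while the E-enol acetate and the secondary carbinol stay intact.

Step 8
Reactants: 9 tert-butyl (2S,3Z,5E)-3-iodo-2,5-dimethyl-2-{[(2R)-2-methylbutanoyl]oxy}hepta-3,5-dienoate; 14 (1E,3R)-3-hydroxy-6-oxohex-1-en-4-yn-1-yl acetate
Product: 15 tert-butyl (2R,3E,7R,8E)-9-acetoxy-4,7-dihydroxy-2-methyl-2-{[(2R)-2-methylbutanoyl]oxy}-3-[(2E)-2-methylbut-2-en-1-ylidene]non-8-en-5-ynoate (both C4 epimers; C4 of this name is C8)
Conditions: CrCl2 (6 equiv), NiCl2 (1 mol%), DMSO/THF, rt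
Reagents that add atoms: none
Why: Nozaki–Hiyama–Kishi coupling, in which the alkenylchromium species formed from the iodide with retention adds 1,2 to the aldehyde in the presence of the esters, the enol acetate and the free OH; the new C8 carbinol is formed as both epimers, which converge in step 10.

Step 9
Reactants: 15 tert-butyl (2R,3E,7R,8E)-9-acetoxy-4,7-dihydroxy-2-methyl-2-{[(2R)-2-methylbutanoyl]oxy}-3-[(2E)-2-methylbut-2-en-1-ylidene]non-8-en-5-ynoate
Product: 18 tert-butyl (2R,3E,8E)-9-acetoxy-4-hydroxy-2-methyl-2-{[(2R)-2-methylbutanoyl]oxy}-3-[(2E)-2-methylbut-2-en-1-ylidene]nona-5,6,8-trienoate with (aR) allene axis (both C4 epimers), via sulfonylhydrazine adduct 16 (not isolated), via propargylic diazene 17 (not isolated)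
Conditions: PPh3, DEAD, 2-nitrobenzenesulfonyl hydrazide (NBSH), THF, −15 °C; then rt; rapid filtration through neutral alumina, kept cold
Reagents that add atoms: none
Why: Myers allene synthesis, in which Mitsunobu displacement with inversion occurs at the unhindered C1–OH (the C8–OH sits next to a fully substituted alkene carbon and should not be displaced), and loss of sulfinic acid followed by syn retro-ene loss of N2 delivers H to C9 anti to the departed oxygen, so the (R) carbinol is transcribed into the (aR) axis.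

Step 10
Reactants: 18 tert-butyl (2R,3E,8E)-9-acetoxy-4-hydroxy-2-methyl-2-{[(2R)-2-methylbutanoyl]oxy}-3-[(2E)-2-methylbut-2-en-1-ylidene]nona-5,6,8-trienoate with (aR) allene axis
Product: 20 tert-butyl (2R)-2-[(4aR,5R,6S)-6-acetoxy-4a,5-dimethyl-2-oxo-2,4a,5,6-tetrahydronaphthalen-3-yl]-2-{[(2R)-2-methylbutanoyl]oxy}propanoate, via allenyl dienyl ketone 19 (not isolated)
Conditions: DMP (1,1,1-triacetoxy-1,1-dihydro-1,2-benziodoxol-3(1H)-one), pyridine, CH2Cl2, 0 °C; cold aq. NaHCO3/Na2S2O3 wash; then PhMe (0.003 M), BHT, 80 °C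
Reagents that add atoms: none
Why: Oxidation of the doubly activated C8 carbinol gives ketone 19, which should undergo a concerted suprafacial intramolecular [4+2] cycloaddition of the vinylallene diene C10=C1–C2=C3(OAc) with the C4=C5 alkene, forming C5–C10 and C3–C4 together. The closest known reaction type is the intramolecular Diels–Alder reaction of vinylallenes tethered through the allene terminus. Ring A is closed as the cyclohexene of the cycloaddition itself and ring B by the C5–C10 bond across the four-atom tether C6=C7–C8(=O)–C9, the remaining allene π bond becoming C9=C10 of the cross-conjugated dienone. Because C9 lies on the allene axis, the tether can only sit exo and both methyl groups are endo; the E tiglyl geometry keeps C4-Me and C5-Me cis and the E enol acetate places the outside OAc cis to them, which gives the all-cis triad. The absolute sense follows from the (aR) axis, since the dienophile must add to the diene face that carries C8, giving 3S,4R,5R. The step needs periselectivity over intermolecular dimerisation and acid-induced Nazarov closure, which high dilution, neutral conditions and a radical inhibitor should secure, while regiochemistry is fixed by the tether.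

Step 11
Reactants: 20 tert-butyl (2R)-2-[(4aR,5R,6S)-6-acetoxy-4a,5-dimethyl-2-oxo-2,4a,5,6-tetrahydronaphthalen-3-yl]-2-{[(2R)-2-methylbutanoyl]oxy}propanoate
Product: 21 tert-butyl (2R)-2-[(4aR,5R,6S)-6-acetoxy-4a,5-dimethyl-2-oxo-2,4a,5,6,7,8-hexahydronaphthalen-3-yl]-2-{[(2R)-2-methylbutanoyl]oxy}propanoate
Conditions: H2 (1 atm), RhCl(PPh3)3 (10 mol%), PhH, rt
Reagents that add atoms: none
Why: Homogeneous hydrogenation with RhCl(PPh3)3 should be selective for the unhindered cis-disubstituted C1=C2 bond (the γ,δ bond of the linear dienone) over the two trisubstituted conjugated alkenes of ring B, and no stereocentre is formed or touched.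

Step 12
Reactants: 21 tert-butyl (2R)-2-[(4aR,5R,6S)-6-acetoxy-4a,5-dimethyl-2-oxo-2,4a,5,6,7,8-hexahydronaphthalen-3-yl]-2-{[(2R)-2-methylbutanoyl]oxy}propanoate
Product: 22 (2R)-2-[(4aR,5R,6S)-6-acetoxy-4a,5-dimethyl-2-oxo-2,4a,5,6,7,8-hexahydronaphthalen-3-yl]-2-{[(2R)-2-methylbutanoyl]oxy}propanoic acid (target)
Conditions: TFA/CH2Cl2 (1:4), 0 °C
Reagents that add atoms: none
Why: Acidolysis of the tert-butyl ester by loss of isobutene should free the C12 acid without touching the acetate, the tertiary 2-methylbutanoate or the dienone.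

**Compound list**

1 | (E)-2-methylbut-2-enal (tiglic aldehyde) | C/C=C(\C)C=O | starting material
2 | (E)-3-methylpent-3-en-1-yne | C#C/C(C)=C/C | intermediate
3 | tert-butyl 2-oxopropanoate (tert-butyl pyruvate) | CC(=O)C(=O)OC(C)(C)C | starting material
4 | tert-butyl (2R,5E)-2-hydroxy-2,5-dimethylhept-5-en-3-ynoate | O[C@@](C)(C(=O)OC(C)(C)C)C#C/C(C)=C/C | intermediate
5 | tert-butyl (2S,3Z,5E)-2-hydroxy-2,5-dimethyl-3-(tributylstannyl)hepta-3,5-dienoate | O[C@@](C)(C(=O)OC(C)(C)C)/C(=C/C(C)=C/C)[Sn](CCCC)(CCCC)CCCC | intermediate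
6 | tert-butyl (2S,3Z,5E)-2-hydroxy-3-iodo-2,5-dimethylhepta-3,5-dienoate | O[C@@](C)(C(=O)OC(C)(C)C)/C(I)=C/C(C)=C/C | intermediate
7 | (R)-2-methylbutanoic acid | CC[C@@H](C)C(=O)O | starting material
8 | (R)-2-methylbutanoyl chloride | CC[C@@H](C)C(Cl)=O | intermediate
9 | tert-butyl (2S,3Z,5E)-3-iodo-2,5-dimethyl-2-{[(2R)-2-methylbutanoyl]oxy}hepta-3,5-dienoate | CC[C@@H](C)C(=O)O[C@@](C)(C(=O)OC(C)(C)C)/C(I)=C/C(C)=C/C | intermediate
10 | tetrabutylammonium (E)-3-oxoprop-1-en-1-olate (malondialdehyde tetrabutylammonium salt) | [O-]/C=C/C=O.CCCC[N+](CCCC)(CCCC)CCCC | starting material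
11 | (E)-3-oxoprop-1-en-1-yl acetate | CC(=O)O/C=C/C=O | intermediate
12 | 3,3-diethoxyprop-1-yne | CCOC(OCC)C#C | starting material
13 | (1E,3R)-6,6-diethoxy-3-hydroxyhex-1-en-4-yn-1-yl acetate | CCOC(OCC)C#C[C@H](O)/C=C/OC(C)=O | intermediate
14 | (1E,3R)-3-hydroxy-6-oxohex-1-en-4-yn-1-yl acetate | O=CC#C[C@H](O)/C=C/OC(C)=O | intermediate
15 | tert-butyl (2R,3E,7R,8E)-9-acetoxy-4,7-dihydroxy-2-methyl-2-{[(2R)-2-methylbutanoyl]oxy}-3-[(2E)-2-methylbut-2-en-1-ylidene]non-8-en-5-ynoate (both C4 epimers) | CC[C@@H](C)C(=O)O[C@@](C)(C(=O)OC(C)(C)C)/C(=C/C(C)=C/C)C(O)C#C[C@H](O)/C=C/OC(C)=O | intermediate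
16 | tert-butyl (2R,3E,7S,8E)-9-acetoxy-4-hydroxy-2-methyl-2-{[(2R)-2-methylbutanoyl]oxy}-3-[(2E)-2-methylbut-2-en-1-ylidene]-7-[1-(2-nitrobenzenesulfonyl)hydrazin-1-yl]non-8-en-5-ynoate | CC[C@@H](C)C(=O)O[C@@](C)(C(=O)OC(C)(C)C)/C(=C/C(C)=C/C)C(O)C#C[C@@H](N(N)S(=O)(=O)c1ccccc1[N+](=O)[O-])/C=C/OC(C)=O | intermediate
17 | tert-butyl (2R,3E,7S,8E)-9-acetoxy-7-diazenyl-4-hydroxy-2-methyl-2-{[(2R)-2-methylbutanoyl]oxy}-3-[(2E)-2-methylbut-2-en-1-ylidene]non-8-en-5-ynoate | CC[C@@H](C)C(=O)O[C@@](C)(C(=O)OC(C)(C)C)/C(=C/C(C)=C/C)C(O)C#C[C@@H](N=N)/C=C/OC(C)=O | intermediate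
18 | tert-butyl (2R,3E,8E)-9-acetoxy-4-hydroxy-2-methyl-2-{[(2R)-2-methylbutanoyl]oxy}-3-[(2E)-2-methylbut-2-en-1-ylidene]nona-5,6,8-trienoate, (aR) axis at C5=C6=C7 of this name (both C4 epimers) | CC[C@@H](C)C(=O)O[C@@](C)(C(=O)OC(C)(C)C)/C(=C/C(C)=C/C)C(O)C([H])=[C@]=C([H])/C=C/OC(C)=O | intermediate
19 | tert-butyl (2R,3Z,8E)-9-acetoxy-2-methyl-2-{[(2R)-2-methylbutanoyl]oxy}-3-[(2E)-2-methylbut-2-en-1-ylidene]-4-oxonona-5,6,8-trienoate, (aR) axis | CC[C@@H](C)C(=O)O[C@@](C)(C(=O)OC(C)(C)C)/C(=C/C(C)=C/C)C(=O)C([H])=[C@]=C([H])/C=C/OC(C)=O | intermediate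
20 | tert-butyl (2R)-2-[(4aR,5R,6S)-6-acetoxy-4a,5-dimethyl-2-oxo-2,4a,5,6-tetrahydronaphthalen-3-yl]-2-{[(2R)-2-methylbutanoyl]oxy}propanoate | CC[C@@H](C)C(=O)O[C@@](C)(C(=O)OC(C)(C)C)C1=C[C@@]2(C)C(=CC1=O)C=C[C@H](OC(C)=O)[C@@H]2C | intermediate
21 | tert-butyl (2R)-2-[(4aR,5R,6S)-6-acetoxy-4a,5-dimethyl-2-oxo-2,4a,5,6,7,8-hexahydronaphthalen-3-yl]-2-{[(2R)-2-methylbutanoyl]oxy}propanoate | CC[C@@H](C)C(=O)O[C@@](C)(C(=O)OC(C)(C)C)C1=C[C@@]2(C)C(=CC1=O)CC[C@H](OC(C)=O)[C@@H]2C | intermediate
22 | (2R)-2-[(4aR,5R,6S)-6-acetoxy-4a,5-dimethyl-2-oxo-2,4a,5,6,7,8-hexahydronaphthalen-3-yl]-2-{[(2R)-2-methylbutanoyl]oxy}propanoic acid | CC[C@@H](C)C(=O)O[C@@](C)(C(=O)O)C1=C[C@@]2(C)C(=CC1=O)CC[C@H](OC(C)=O)[C@@H]2C | target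

**Step count.** Total: 12 steps. Longest linear sequence: 9 steps (1 → 2 → 4 → 6 → 9 → 15 → 18 → 20 → 22, with 21 before 22).

**Steps most likely to fail**

Step 10 (key cycloaddition). The allenyl ketone may dimerise by intermolecular cycloaddition, close by an acid-induced Nazarov pathway, or lose the E geometry of the C4=C5 alkene through reversible oxa-6π closure, before the unactivated trisubstituted dienophile reacts. The fallback sets out from 18 and changes the order of events. Carbinol 18 itself would be heated (PhMe, BHT, 90–110 °C, high dilution); the allene then carries no activated dienophile and cannot undergo Nazarov closure. This should give tert-butyl (2R)-2-[(4aR,5R,6S)-6-acetoxy-2-hydroxy-4a,5-dimethyl-2,4a,5,6-tetrahydronaphthalen-3-yl]-2-{[(2R)-2-methylbutanoyl]oxy}propanoate F1 as both carbinol epimers. Oxidation of the bis-allylic alcohol with MnO2 in CH2Cl2 would then return to 20.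

Step 9 (allene formation on the diol). Mitsunobu activation may be unselective between the two carbinols, or the allylic and propargylic C1 centre may ionise with loss of configurational information. The fallback sets out from 13 and moves the transposition ahead of the fragment union, so that only one hydroxyl is present. The same PPh3/DEAD/NBSH conditions applied to 13 should give (1E)-6,6-diethoxyhexa-1,3,4-trien-1-yl acetate with (aR) axis F2. Acetal hydrolysis (Amberlyst-15, wet acetone, 0 °C) would give (1E)-6-oxohexa-1,3,4-trien-1-yl acetate with (aR) axis F3, used at once in dilute solution. CrCl2/NiCl2 coupling of F3 with iodide 9 would come back to the route at 18.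

Step 8 (fragment union). Coupling of the hindered, α-branched alkenyl iodide may be slow, the alkenylchromium species may undergo β-elimination of the acyloxy group, or nickel may insert into the alkyne of the partner. The fallback sets out from 9 and 11 and reverses the polarity of the union. Reductive carbonylation of 9 (Pd(PPh3)4, CO, Bu3SnH, THF, 50 °C) would give tert-butyl (2R,3Z,5E)-3-formyl-2,5-dimethyl-2-{[(2R)-2-methylbutanoyl]oxy}hepta-3,5-dienoate F4. Alkynylation of 11 with ethynyltrimethylsilane (Me2Zn, (S,S)-ProPhenol) would give (1E,3R)-3-hydroxy-5-(trimethylsilyl)pent-1-en-4-yn-1-yl acetate F5. C-desilylation (Bu4NF buffered with AcOH, −20 °C) would give (1E,3R)-3-hydroxypent-1-en-4-yn-1-yl acetate F6. Addition of the zinc alkynylide of F6 (Me2Zn, PhMe) to aldehyde F4 would come back to the route at 15, and this path also avoids the acetal hydrolysis of step 7.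

Further compounds
F1 | step 10 | tert-butyl (2R)-2-[(4aR,5R,6S)-6-acetoxy-2-hydroxy-4a,5-dimethyl-2,4a,5,6-tetrahydronaphthalen-3-yl]-2-{[(2R)-2-methylbutanoyl]oxy}propanoate (both carbinol epimers) | CC[C@@H](C)C(=O)O[C@@](C)(C(=O)OC(C)(C)C)C1=C[C@@]2(C)C(=CC1O)C=C[C@H](OC(C)=O)[C@@H]2C
F2 | step 9 | (1E)-6,6-diethoxyhexa-1,3,4-trien-1-yl acetate, (aR) axis | CCOC(OCC)C([H])=[C@]=C([H])/C=C/OC(C)=O
F3 | step 9 | (1E)-6-oxohexa-1,3,4-trien-1-yl acetate, (aR) axis | O=CC([H])=[C@]=C([H])/C=C/OC(C)=O
F4 | step 8 | tert-butyl (2R,3Z,5E)-3-formyl-2,5-dimethyl-2-{[(2R)-2-methylbutanoyl]oxy}hepta-3,5-dienoate | CC[C@@H](C)C(=O)O[C@@](C)(C(=O)OC(C)(C)C)/C(C=O)=C/C(C)=C/C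
F5 | step 8 | (1E,3R)-3-hydroxy-5-(trimethylsilyl)pent-1-en-4-yn-1-yl acetate | C[Si](C)(C)C#C[C@H](O)/C=C/OC(C)=O
F6 | step 8 | (1E,3R)-3-hydroxypent-1-en-4-yn-1-yl acetate | C#C[C@H](O)/C=C/OC(C)=O
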